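**Strategy.** The ten-membered carbocycle contains the 1,5-diene C10=C1–C2–C3–C4=C5, and C2–C3 is its central σ-bond. That bond is therefore made by a [3,3] shift: an anionic oxy-Cope ring expansion of a trans-1,2-dialkenylcyclohexanol (six-membered ring C5–C10, with C5–C10 bonded and C10 carrying O⁻ in place of the methyl). One operation forms C2–C3, opens the cyclodecadiene and fixes both ring-olefin geometries. The enolate is trapped as the C10 enol triflate and then methylated. The all-cis C6/C7/C8 triad is built on the cyclohexane template by Ireland–Claisen chirality transfer from an enzymatically desymmetrised cis-cyclohexene-1,4-diol derivative and a lactonising conjugate addition.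

Key step: step 14

Remark: the target is read as (6R,7S,8S,11R) with a cis-fused 6,12-lactone, O8 cis to C11, and ring-trans C1=C10 and C4=C5 bonds. Atom labels C1–C15 are germacrane numbers (C14 = methyl on C10, C15 = CH2OH on C4). In every intermediate O6, C11 (on C7) and O8 lie on one face of the carbocycle, and the SMILES define the absolute configuration.

**Step 1**
Reactants: 1 cyclohexa-1,3-diene
Product: 2 cis-cyclohex-2-ene-1,4-diyl diacetate (meso)
Conditions: Pd(OAc)2 (cat.), LiCl (cat.), LiOAc, p-benzoquinone, AcOH, 25 °C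
Reagents that add atoms: acetic acid, CC(=O)O
Why: Palladium-catalysed 1,4-diacetoxylation of a conjugated diene; in the presence of chloride the π-allyl intermediate is attacked by external acetate, which should give the cis (meso) diacetate.

**Step 2**
Reactants: 2 cis-cyclohex-2-ene-1,4-diyl diacetate
Product: 3 (1R,4S)-4-hydroxycyclohex-2-en-1-yl acetate
Conditions: lipase from Pseudomonas cepacia, phosphate buffer pH 7, 25 °C
Reagents that add atoms: none
Why: Enzymatic desymmetrisation of a meso diester (enantiotopic-group-selective hydrolysis) should cleave the acetate on the (S)-configured carbon and so fix the absolute configuration that is later relayed to C7, C6 and C11.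

**Step 3**
Reactants: 3 (1R,4S)-4-hydroxycyclohex-2-en-1-yl acetate
Product: 4 (1R,4S)-4-(tert-butyldimethylsilyloxy)cyclohex-2-en-1-yl acetate
Conditions: t-BuMe2SiCl, imidazole, DMF, 25 °C
Reagents that add atoms: tert-butyldimethylsilyl chloride, CC(C)(C)[Si](C)(C)Cl
Why: Imidazole-mediated silyl ether formation protects the oxygen that becomes O8.

**Step 4**
Reactants: 4 (1R,4S)-4-(tert-butyldimethylsilyloxy)cyclohex-2-en-1-yl acetate
Product: 8 methyl 2-[(1R,6S)-6-(tert-butyldimethylsilyloxy)cyclohex-2-en-1-yl]acetate, via silyl ketene acetal 5 (not isolated), via trimethylsilyl ester 6 (not isolated), via carboxylic acid 7 (not isolated)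
Conditions: LiN(i-Pr)2, Me3SiCl, THF, −78 → 60 °C; dilute HCl work-up; then MeI, K2CO3, DMF, 25 °C
Reagents that add atoms: iodomethane, CI
Why: Ireland–Claisen rearrangement: the suprafacial [3,3] shift forms the C7–C11 bond on the ring face from which the C5–O bond departs, i.e. cis to the C8 silyloxy group, and the crude acid is O-methylated for the following steps.

**Step 5**
Reactants: 8 methyl 2-[(1R,6S)-6-(tert-butyldimethylsilyloxy)cyclohex-2-en-1-yl]acetate
Product: 9 methyl 2-[(1R,6S)-6-(tert-butyldimethylsilyloxy)-4-oxocyclohex-2-en-1-yl]acetate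
Conditions: Rh2(cap)4 (cat., cap = caprolactamate), t-BuOOH (70% in water), 1,2-dichloroethane, 40 °C
Reagents that add atoms: tert-butyl hydroperoxide, CC(C)(C)OO
Why: Dirhodium-catalysed allylic C–H oxidation should convert the unhindered allylic CH2 (C10) into the enone carbonyl, since the other allylic site (C7–H) is tertiary and flanked by the side chain and the silyloxy group.

**Step 6**
Reactants: 9 methyl 2-[(1R,6S)-6-(tert-butyldimethylsilyloxy)-4-oxocyclohex-2-en-1-yl]acetate
Product: 10 methyl 2-[(1R,6S)-6-(tert-butyldimethylsilyloxy)-3-iodo-4-oxocyclohex-2-en-1-yl]acetate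
Conditions: I2, pyridine, CH2Cl2, 0 → 25 °C
Reagents that add atoms: iodine, II
Why: α-Iodination of a cyclic enone (pyridine addition, iodination, elimination) installs the coupling handle at C5.

**Step 7**
Reactants: 11 2-bromoprop-2-en-1-ol
Product: 12 (2-bromoprop-2-en-1-yloxy)(tert-butyl)diphenylsilane
Conditions: t-BuPh2SiCl, imidazole, CH2Cl2, 25 °C
Reagents that add atoms: tert-butyldiphenylsilyl chloride, CC(C)(C)[Si](Cl)(c1ccccc1)c1ccccc1
Why: Silyl ether formation protects the future C15 hydroxyl with a bulky group that resists silyl migration to carbon in the next step.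

**Step 8**
Reactants: 10 methyl 2-[(1R,6S)-6-(tert-butyldimethylsilyloxy)-3-iodo-4-oxocyclohex-2-en-1-yl]acetate; 12 (2-bromoprop-2-en-1-yloxy)(tert-butyl)diphenylsilane
Product: 15 methyl 2-[(1R,6S)-3-[3-(tert-butyldiphenylsilyloxy)prop-1-en-2-yl]-6-(tert-butyldimethylsilyloxy)-4-oxocyclohex-2-en-1-yl]acetate, via alkenyllithium 13 (not isolated), via alkenylzinc chloride 14 (not isolated)
Conditions: 12, t-BuLi (2 equiv), Et2O, −78 °C; ZnCl2, THF; then 10, Pd(PPh3)4 (cat.), THF, 25 °C
Reagents that add atoms: none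
Why: Negishi coupling (bromine–lithium exchange, transmetallation to zinc, zerovalent-palladium-catalysed coupling with the α-iodoenone) attaches the C3–C4(C15) alkenyl unit to C5 under non-basic conditions.

**Step 9**
Reactants: 15 methyl 2-[(1R,6S)-3-[3-(tert-butyldiphenylsilyloxy)prop-1-en-2-yl]-6-(tert-butyldimethylsilyloxy)-4-oxocyclohex-2-en-1-yl]acetate
Product: 17 all-cis keto lactone (hexahydro-1-benzofuran-2,6-dione core: lactone O on C6, OSi-t-BuMe2 on C8, ketone C10, alkenyl on C5), via keto acid 16 (not isolated)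
Conditions: Me3SnOH, 1,2-dichloroethane, 70 °C; dilute HCl wash; then camphorsulfonic acid (cat.), CH2Cl2, 0 → 25 °C
Reagents that add atoms: trimethyltin hydroxide, C[Sn](C)(C)O
Why: Neutral tin-hydroxide ester cleavage avoids base-induced β-elimination of the C8 silyloxy group, and the acid then adds to C6 of the dienone (intramolecular oxa-Michael addition, 5-exo-trig), necessarily from the face of the C7 side chain so that O6 is cis to C11, while kinetic α-protonation of the dienol from the face opposite the new lactone should place the C5 alkenyl group cis to O6.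

**Step 10**
Reactants: 17 all-cis keto lactone
Product: 18 tertiary vinyl carbinol lactone (C10 bears OH and CH=CH2; vinyl trans to the C5 alkenyl group)
Conditions: CeCl3, CH2=CHMgBr, THF, −78 °C
Reagents that add atoms: vinylmagnesium bromide, C=C[Mg]Br
Why: CeCl3-promoted Grignard 1,2-addition (suppresses enolisation and β-elimination of the β-acyloxy ketone) should occur by equatorial attack, anti to the two axial oxygens O6 and O8, giving the vinyl group trans to the equatorial C5 alkenyl group.

**Step 11**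
Reactants: 18 tertiary vinyl carbinol lactone
Product: 20 α-methyl lactone (C11 methyl on the convex face, 11R), via dilithium alkoxide enolate 19 (not isolated)
Conditions: LiN(i-Pr)2 (2.2 equiv), THF, −78 °C; then MeI, −78 → −40 °C
Reagents that add atoms: iodomethane, CI
Why: Lactone enolate alkylation from the convex face of the cis-fused bicycle should place the methyl trans to the C7–C8 bond, which is the C11 configuration of the target.

**Step 12**
Reactants: 20 α-methyl lactone
Product: 21 γ-hydroxy N-methoxy-N-methylamide (cyclohexane with C10 OH/vinyl, C5 alkenyl, C6 OH, C7 CH(CH3)C(O)N(OMe)Me, C8 OSi-t-BuMe2)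
Conditions: Me3Al, MeNH(OMe)·HCl, CH2Cl2, 0 → 25 °C
Reagents that add atoms: N,O-dimethylhydroxylamine hydrochloride, CNOC.Cl
Why: Aluminium-amide aminolysis of the lactone removes the acidic lactone α-proton and the electrophilic ester before the alkoxide chemistry, while keeping C12 at the acid oxidation level.

**Step 13**
Reactants: 21 γ-hydroxy N-methoxy-N-methylamide
Product: 22 C6 triethylsilyl ether with free tertiary C10 hydroxyl
Conditions: Et3SiCl, imidazole, DMF, 0 °C
Reagents that add atoms: chlorotriethylsilane, CC[Si](Cl)(CC)CC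
Why: Silyl ether formation is selective for the secondary C6 hydroxyl over the tertiary allylic one and prevents relactonisation.

**Step 14**
Reactants: 22 C6 triethylsilyl ether with free tertiary C10 hydroxyl
Product: 25 ten-membered C10 enol triflate (C9 trans to C2 across C1=C10; C3 trans to C6 across C4=C5), via potassium alkoxide 23 (not isolated), via potassium enolate 24 (not isolated)
Conditions: KN(SiMe3)2 (1.2 equiv), 18-crown-6, THF, −78 → 25 °C; then PhN(SO2CF3)2, −78 → 0 °C
Reagents that add atoms: N-phenylbis(trifluoromethanesulfonimide), O=S(=O)(N(c1ccccc1)S(=O)(=O)C(F)(F)F)C(F)(F)F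
Why: The crown-ether-separated potassium alkoxide 23 should undergo a [3,3]-sigmatropic shift through a chair transition state with the C10 vinyl and C5 alkenyl groups both equatorial on the cyclohexane, so that C5–C10 breaks, C2–C3 forms and the ten-membered enolate 24 results. The closest known reaction type is the anionic oxy-Cope ring expansion of trans-1,2-divinylcyclohexanols to cyclodec-5-enones with in situ O-sulfonylation of the enolate. The ten-membered ring is closed by a four-atom ring expansion through a six-centre pericyclic array, not by end-to-end cyclisation, so no high dilution is needed. No stereocentre is created: the stereocentres C5 and C10 are converted into two olefin geometries, the trans-diequatorial arrangement giving the ring-trans C4=C5 bond and the C1=C10 enolate with C9 trans to C2, while C6, C7, C8 and C11 are untouched. The step needs a regiochemically intact enolate (no proton transfer to C9, which would open β-elimination of the C8 silyloxy group) and O-sulfonylation; the absence of a proton source, the non-enolisable amide and immediate low-temperature trapping should secure this.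

**Step 15**
Reactants: 25 ten-membered C10 enol triflate
Product: 26 (1(10)E,4Z)-germacradiene amide (C14 methyl on C10; C6 OSiEt3, C8 OSi-t-BuMe2, C15 OSi-t-BuPh2, C12 N-methoxy-N-methylamide)
Conditions: Me2Zn, Pd(PPh3)4 (cat.), THF, 25 °C
Reagents that add atoms: dimethylzinc, C[Zn]C
Why: Negishi methylation of the enol triflate proceeds with retention of olefin geometry and delivers the C14 methyl on the E-configured C1=C10 bond, and dimethylzinc does not attack the amide.

**Step 16**
Reactants: 26 (1(10)E,4Z)-germacradiene amide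
Product: 29 8-hydroxy-6,12-lactone with C15 OSi-t-BuPh2, via hydroxy amide 27 (not isolated), via silylated lactone 28 (not isolated)
Conditions: HF·pyridine, pyridine, THF, 0 °C then 25 °C
Reagents that add atoms: none
Why: Buffered HF·pyridine cleaves the triethylsilyl ether first and the freed C6 hydroxyl should cyclise onto the N-methoxy-N-methylamide (γ-lactonisation) while O8 is still silylated, which fixes the 6,12-lactone; at 25 °C the secondary tert-butyldimethylsilyl ether is then removed while the primary tert-butyldiphenylsilyl ether should survive.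

**Step 17**
Reactants: 30 ethyl 2-(hydroxymethyl)prop-2-enoate
Product: 31 ethyl 2-[(tert-butyldimethylsilyloxy)methyl]prop-2-enoate
Conditions: t-BuMe2SiCl, imidazole, DMF, 25 °C
Reagents that add atoms: tert-butyldimethylsilyl chloride, CC(C)(C)[Si](C)(C)Cl
Why: Silyl ether formation masks the side-chain hydroxyl so that the acid can be activated without self-esterification.

**Step 18**
Reactants: 31 ethyl 2-[(tert-butyldimethylsilyloxy)methyl]prop-2-enoate
Product: 32 2-[(tert-butyldimethylsilyloxy)methyl]prop-2-enoic acid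
Conditions: LiOH, THF/H2O, 0 °C; dilute HCl to pH 4
Reagents that add atoms: lithium hydroxide, [Li+].[OH-]
Why: Ester saponification at low temperature gives the acid, the silyl ether being stable to cold aqueous hydroxide.

**Step 19**
Reactants: 29 8-hydroxy-6,12-lactone with C15 OSi-t-BuPh2; 32 2-[(tert-butyldimethylsilyloxy)methyl]prop-2-enoic acid
Product: 34 bis-silylated target (8-O-acyl ester), via mixed anhydride 33 (not isolated)
Conditions: 32, 2,4,6-trichlorobenzoyl chloride, Et3N, toluene, 25 °C; then 29, 4-(dimethylamino)pyridine, 25 °C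
Reagents that add atoms: none
Why: Yamaguchi esterification acylates the hindered secondary C8 hydroxyl, the only free hydroxyl, without touching the lactone or the C8 configuration.

**Step 20**
Reactants: 34 bis-silylated target
Product: 35 target CNP0167163.2
Conditions: Bu4NF, AcOH, THF, 0 → 25 °C
Reagents that add atoms: none
Why: Acetic-acid-buffered fluoride desilylation should remove both primary silyl ethers without acyl migration, conjugate addition to the acrylate or transannular reaction of the diene.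

**Compound list**

1 | cyclohexa-1,3-diene | C1=CC=CCC1 | starting material
2 | cis-cyclohex-2-ene-1,4-diyl diacetate (meso) | CC(=O)O[C@H]1C=C[C@@H](OC(C)=O)CC1 | intermediate
3 | (1R,4S)-4-hydroxycyclohex-2-en-1-yl acetate | CC(=O)O[C@H]1C=C[C@@H](O)CC1 | intermediate
4 | (1R,4S)-4-(tert-butyldimethylsilyloxy)cyclohex-2-en-1-yl acetate | CC(=O)O[C@H]1C=C[C@@H](O[Si](C)(C)C(C)(C)C)CC1 | intermediate
5 | trimethylsilyl ketene acetal of 4 | C=C(O[Si](C)(C)C)O[C@H]1C=C[C@@H](O[Si](C)(C)C(C)(C)C)CC1 | intermediate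
6 | trimethylsilyl 2-[(1R,6S)-6-(tert-butyldimethylsilyloxy)cyclohex-2-en-1-yl]acetate | C[Si](C)(C)OC(=O)C[C@@H]1C=CCC[C@@H]1O[Si](C)(C)C(C)(C)C | intermediate
7 | 2-[(1R,6S)-6-(tert-butyldimethylsilyloxy)cyclohex-2-en-1-yl]acetic acid | OC(=O)C[C@@H]1C=CCC[C@@H]1O[Si](C)(C)C(C)(C)C | intermediate
8 | methyl 2-[(1R,6S)-6-(tert-butyldimethylsilyloxy)cyclohex-2-en-1-yl]acetate (side chain cis to OSi) | COC(=O)C[C@@H]1C=CCC[C@@H]1O[Si](C)(C)C(C)(C)C | intermediate
9 | methyl 2-[(1R,6S)-6-(tert-butyldimethylsilyloxy)-4-oxocyclohex-2-en-1-yl]acetate | COC(=O)C[C@@H]1C=CC(=O)C[C@@H]1O[Si](C)(C)C(C)(C)C | intermediate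
10 | methyl 2-[(1R,6S)-6-(tert-butyldimethylsilyloxy)-3-iodo-4-oxocyclohex-2-en-1-yl]acetate | COC(=O)C[C@@H]1C=C(I)C(=O)C[C@@H]1O[Si](C)(C)C(C)(C)C | intermediate
11 | 2-bromoprop-2-en-1-ol | C=C(Br)CO | starting material
12 | (2-bromoprop-2-en-1-yloxy)(tert-butyl)diphenylsilane | C=C(Br)CO[Si](c1ccccc1)(c1ccccc1)C(C)(C)C | intermediate
13 | [3-(tert-butyldiphenylsilyloxy)prop-1-en-2-yl]lithium | [Li]C(=C)CO[Si](c1ccccc1)(c1ccccc1)C(C)(C)C | intermediate
14 | [3-(tert-butyldiphenylsilyloxy)prop-1-en-2-yl]zinc chloride | Cl[Zn]C(=C)CO[Si](c1ccccc1)(c1ccccc1)C(C)(C)C | intermediate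
15 | methyl 2-[(1R,6S)-3-[3-(tert-butyldiphenylsilyloxy)prop-1-en-2-yl]-6-(tert-butyldimethylsilyloxy)-4-oxocyclohex-2-en-1-yl]acetate | COC(=O)C[C@@H]1C=C(C(=C)CO[Si](c2ccccc2)(c2ccccc2)C(C)(C)C)C(=O)C[C@@H]1O[Si](C)(C)C(C)(C)C | intermediate
16 | 2-[(1R,6S)-3-[3-(tert-butyldiphenylsilyloxy)prop-1-en-2-yl]-6-(tert-butyldimethylsilyloxy)-4-oxocyclohex-2-en-1-yl]acetic acid | OC(=O)C[C@@H]1C=C(C(=C)CO[Si](c2ccccc2)(c2ccccc2)C(C)(C)C)C(=O)C[C@@H]1O[Si](C)(C)C(C)(C)C | intermediate
17 | all-cis keto lactone: 4-(tert-butyldimethylsilyloxy)-7-[3-(tert-butyldiphenylsilyloxy)prop-1-en-2-yl]hexahydro-1-benzofuran-2,6-dione, with H3a, H4, H7 and H7a on one face | CC(C)(C)[Si](C)(C)O[C@H]1CC(=O)[C@@H](C(=C)CO[Si](c2ccccc2)(c2ccccc2)C(C)(C)C)[C@H]2OC(=O)C[C@@H]12 | intermediate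
18 | tertiary vinyl carbinol lactone: 17 with C6 of the benzofuranone (= C10) as C(OH)(CH=CH2), vinyl trans to the neighbouring alkenyl group | CC(C)(C)[Si](C)(C)O[C@H]1C[C@](O)(C=C)[C@@H](C(=C)CO[Si](c2ccccc2)(c2ccccc2)C(C)(C)C)[C@H]2OC(=O)C[C@@H]12 | intermediate
19 | dilithium alkoxide/lactone enolate of 18 | [Li+].[Li+].CC(C)(C)[Si](C)(C)O[C@H]1C[C@]([O-])(C=C)[C@@H](C(=C)CO[Si](c2ccccc2)(c2ccccc2)C(C)(C)C)[C@H]2OC([O-])=C[C@@H]12 | intermediate
20 | α-methyl lactone: 18 with a convex-face methyl on the lactone α-carbon (C11, 11R) | CC(C)(C)[Si](C)(C)O[C@H]1C[C@](O)(C=C)[C@@H](C(=C)CO[Si](c2ccccc2)(c2ccccc2)C(C)(C)C)[C@H]2OC(=O)[C@H](C)[C@@H]12 | intermediate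
21 | γ-hydroxy N-methoxy-N-methylamide: (2R)-2-substituted propanamide on a cyclohexane carrying C10 OH/vinyl, C5 alkenyl, C6 OH and C8 OSi-t-BuMe2 (O6, C11, O8 and the C5 alkenyl group all cis) | CC(C)(C)[Si](C)(C)O[C@H]1C[C@](O)(C=C)[C@@H](C(=C)CO[Si](c2ccccc2)(c2ccccc2)C(C)(C)C)[C@@H](O)[C@H]1[C@@H](C)C(=O)N(C)OC | intermediate
22 | C6 triethylsilyl ether of 21 (tertiary C10 hydroxyl free) | CC(C)(C)[Si](C)(C)O[C@H]1C[C@](O)(C=C)[C@@H](C(=C)CO[Si](c2ccccc2)(c2ccccc2)C(C)(C)C)[C@@H](O[Si](CC)(CC)CC)[C@H]1[C@@H](C)C(=O)N(C)OC | intermediate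
23 | potassium alkoxide of 22 | [K+].CC(C)(C)[Si](C)(C)O[C@H]1C[C@]([O-])(C=C)[C@@H](C(=C)CO[Si](c2ccccc2)(c2ccccc2)C(C)(C)C)[C@@H](O[Si](CC)(CC)CC)[C@H]1[C@@H](C)C(=O)N(C)OC | intermediate
24 | potassium enolate of the ten-membered C10 ketone (enolate C1=C10, ring-trans C4=C5) | [K+].CC(C)(C)[Si](C)(C)O[C@H]1C/C([O-])=C/CC/C(CO[Si](c2ccccc2)(c2ccccc2)C(C)(C)C)=C/[C@@H](O[Si](CC)(CC)CC)[C@H]1[C@@H](C)C(=O)N(C)OC | intermediate
25 | ten-membered C10 enol triflate (C9 trans to C2; C3 trans to C6) | CC(C)(C)[Si](C)(C)O[C@H]1C/C(OS(=O)(=O)C(F)(F)F)=C/CC/C(CO[Si](c2ccccc2)(c2ccccc2)C(C)(C)C)=C/[C@@H](O[Si](CC)(CC)CC)[C@H]1[C@@H](C)C(=O)N(C)OC | intermediate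
26 | N-methoxy-N-methylamide of (1(10)E,4Z,11R)-6-(triethylsilyloxy)-8-(tert-butyldimethylsilyloxy)-15-(tert-butyldiphenylsilyloxy)germacra-1(10),4-dien-12-oic acid (O6, C11, O8 cis) | CC(C)(C)[Si](C)(C)O[C@H]1C/C(C)=C/CC/C(CO[Si](c2ccccc2)(c2ccccc2)C(C)(C)C)=C/[C@@H](O[Si](CC)(CC)CC)[C@H]1[C@@H](C)C(=O)N(C)OC | intermediate
27 | 6-hydroxy analogue of 26 | CC(C)(C)[Si](C)(C)O[C@H]1C/C(C)=C/CC/C(CO[Si](c2ccccc2)(c2ccccc2)C(C)(C)C)=C/[C@@H](O)[C@H]1[C@@H](C)C(=O)N(C)OC | intermediate
28 | cis-fused 6,12-lactone with C8 OSi-t-BuMe2 and C15 OSi-t-BuPh2 | CC(C)(C)[Si](C)(C)O[C@H]1C/C(C)=C/CC/C(CO[Si](c2ccccc2)(c2ccccc2)C(C)(C)C)=C/[C@H]2OC(=O)[C@H](C)[C@@H]12 | intermediate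
29 | (6R,7S,8S,11R)-8-hydroxy-15-(tert-butyldiphenylsilyloxy)germacra-1(10)E,4Z-dien-6,12-olide | O[C@H]1C/C(C)=C/CC/C(CO[Si](c2ccccc2)(c2ccccc2)C(C)(C)C)=C/[C@H]2OC(=O)[C@H](C)[C@@H]12 | intermediate
30 | ethyl 2-(hydroxymethyl)prop-2-enoate | C=C(CO)C(=O)OCC | starting material
31 | ethyl 2-[(tert-butyldimethylsilyloxy)methyl]prop-2-enoate | C=C(CO[Si](C)(C)C(C)(C)C)C(=O)OCC | intermediate
32 | 2-[(tert-butyldimethylsilyloxy)methyl]prop-2-enoic acid | C=C(CO[Si](C)(C)C(C)(C)C)C(=O)O | intermediate
33 | mixed anhydride of 32 with 2,4,6-trichlorobenzoic acid | C=C(CO[Si](C)(C)C(C)(C)C)C(=O)OC(=O)c1c(Cl)cc(Cl)cc1Cl | intermediate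
34 | bis-silylated target: 29 acylated on O8 with 2-[(tert-butyldimethylsilyloxy)methyl]prop-2-enoyl | C=C(CO[Si](C)(C)C(C)(C)C)C(=O)O[C@H]1C/C(C)=C/CC/C(CO[Si](c2ccccc2)(c2ccccc2)C(C)(C)C)=C/[C@H]2OC(=O)[C@H](C)[C@@H]12 | intermediate
35 | CNP0167163.2 | C=C(CO)C(=O)O[C@H]1C/C(C)=C/CC/C(CO)=C/[C@H]2OC(=O)[C@H](C)[C@@H]12 | target

**Step count.** Total: 20 steps. Longest linear sequence: 17 steps (steps 1–6, 8–16, 19, 20).

**Steps most likely to fail**

Step 14 (key step). The ten-membered enolate may transfer a proton so that the enolate shifts toward C9 and the C8 silyloxide is eliminated. O-sulfonylation of the hindered enolate may also be incomplete. Fallback, from 22 back to 25: the potassium alkoxide rearrangement is run as before but quenched at −78 °C with Me3SiCl/Et3N, which traps the enolate faster and gives the trimethylsilyl enol ether F1. After isolation, F1 is converted regiospecifically into triflate 25 with anhydrous CsF and PhN(SO2CF3)2 in 1,2-dimethoxyethane. This separates the sigmatropic step from the sulfonylation.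

Step 9. The conjugate-addition equilibrium may lie on the side of the open dienone acid. The exocyclic double bond may also migrate into conjugation, or the β-oxygen groups may be eliminated. Fallback, from 15 back to 17: 15 is cleaved to acid 16 as before, and 16 is then treated with Me3SiOSO2CF3 and Et3N in CH2Cl2 at −78 °C. This silyl-transfer-driven intramolecular conjugate addition should trap the adduct irreversibly as the lactone silyl dienol ether F2. Protodesilylation with AcOH-buffered Bu4NF at −40 °C (kinetic α-protonation) then gives 17.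

Step 5. The allylic C–H oxidation may show poor site selectivity (attack at C7–H, or allylic transposition) or over-oxidise. Fallback, from 8 back to 9: allylic hydroxylation with SeO2 (cat.) and t-BuOOH in CH2Cl2 (ene reaction then [2,3] shift, which keeps the C5=C6 bond in place) gives the allylic alcohol F3 as a mixture of C10 epimers. Oxidation of F3 with MnO2 in CH2Cl2 gives enone 9.

**Further compounds**

F1 | step 14 | trimethylsilyl enol ether of the ten-membered C10 ketone (same geometry as 25) | CC(C)(C)[Si](C)(C)O[C@H]1C/C(O[Si](C)(C)C)=C/CC/C(CO[Si](c2ccccc2)(c2ccccc2)C(C)(C)C)=C/[C@@H](O[Si](CC)(CC)CC)[C@H]1[C@@H](C)C(=O)N(C)OC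
F2 | step 9 | lactone trimethylsilyl dienol ether (C10 OSiMe3, C5=C10) | CC(C)(C)[Si](C)(C)O[C@H]1CC(O[Si](C)(C)C)=C(C(=C)CO[Si](c2ccccc2)(c2ccccc2)C(C)(C)C)[C@H]2OC(=O)C[C@@H]12
F3 | step 5 | methyl 2-[(1R,6S)-6-(tert-butyldimethylsilyloxy)-4-hydroxycyclohex-2-en-1-yl]acetate (C10 epimers) | COC(=O)C[C@@H]1C=CC(O)C[C@@H]1O[Si](C)(C)C(C)(C)C
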